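**Plan**

- Numbering follows chroman-4-one (O1, C2, C3, C4, C4a, C5–C8, C8a). Ring A (C4a–C5–C6–C7–C8–C8a) is a fully substituted phloroglucinol: oxygens on C5, C7 and C8a alternate with carbon substituents on C4a, C6 and C8, which is the pattern a vinylketene/ynol ether benzannulation lays down with all three oxygens told apart.
- Retrosynthetic cuts: ester/C7–O (temporary δ-lactone), the prenyl C=C (cross-metathesis of an allyl stand-in that survives the acid steps), O1–C2 (oxa-Michael), C4–C4a (Friedel–Crafts), then ring A at C6–C7, C4a–C5 and C7–C8 back to a 3-tert-butoxycyclobutenone and a siloxyalkyne.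
- Forward order: meso anhydride, hemiester, ketene/ynol ether [2+2] (cyclobutenone), benzannulation (ring A), lactone on O–C7, free O–C8a, C4a tigloylation, pyranone ring closure, prenyl, desilylation, lactone methanolysis.
- Stereochemistry: the side-chain centre comes from catalytic desymmetrisation of 3-propylglutaric anhydride and is never enolisable; C2 and C3 come from a quinine-catalysed, kinetically cis-selective oxa-Michael ring closure.

Key step: step 8

Assumption: (DHQD)2AQN is taken to open the glutaric anhydride to the (S)-hemiester and (−)-quinine to give the 2R,3S cis-chromanone from the tigloyl phenol; if either sense proves opposite, the pseudo-enantiomeric alkaloid ((DHQ)2AQN or quinidine) is used with nothing else changed.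

**Route**

Step 1
Reactants: 1 3-propylglutaric acid
Product: 2 3-propylglutaric anhydride
Conditions: Ac2O, reflux; distillation
Reagents that add atoms: none
Why: Cyclodehydration of the 1,5-diacid through a mixed anhydride gives the six-membered meso anhydride, whose propyl-bearing carbon is prochiral.

Step 2
Reactants: 2 3-propylglutaric anhydride
Product: 3 (3S)-3-(2-methoxy-2-oxoethyl)hexanoic acid
Conditions: (DHQD)2AQN [hydroquinidine anthraquinone-1,4-diyl diether] (10 mol %), MeOH (10 equiv), Et2O, −30 °C
Reagents that add atoms: methanol, CO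
Why: Cinchona-alkaloid-catalysed enantioselective methanolysis (desymmetrisation of a meso anhydride by general-base catalysis) differentiates the enantiotopic carbonyl groups and so sets the only side-chain stereocentre, the free-acid arm being the one that later supplies C7 and C8 of ring A.

Step 3
Reactants: 3 (3S)-3-(2-methoxy-2-oxoethyl)hexanoic acid
Product: 4 methyl (3R)-3-(2-chloro-2-oxoethyl)hexanoate
Conditions: (COCl)2, DMF (cat.), CH2Cl2, 0 → 25 °C; used crude
Reagents that add atoms: oxalyl chloride, O=C(Cl)C(=O)Cl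
Why: Acid chloride formation through the Vilsmeier-type chloroiminium species leaves the ester and the β-stereocentre untouched, and keeping the crude chloride at or below room temperature avoids ester/acid chloride interchange that would erode the enantiomeric purity (the descriptor changes to R only because the priorities change).

Step 4
Reactants: 5 trichloroethylene
Product: 7 tert-butyl (E)-1,2-dichlorovinyl ether, via dichloroacetylene 6 (not isolated)
Conditions: KOt-Bu, THF, −78 → 25 °C
Reagents that add atoms: potassium tert-butoxide, CC(C)(C)[O-].[K+]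
Why: Base-induced dehydrochlorination to 6 followed by anti addition of tert-butoxide and a proton across the triple bond (elimination–addition synthesis of 1,2-dichlorovinyl ethers) gives the E ether without isolation of the hazardous alkyne.

Step 5
Reactants: 7 tert-butyl (E)-1,2-dichlorovinyl ether
Product: 10 tert-butoxyacetylene, via 1-tert-butoxy-2-chloroacetylene 8 (not isolated), via lithium tert-butoxyacetylide 9 (not isolated)
Conditions: n-BuLi (2.2 equiv), Et2O, −78 → −30 °C; MeOH, −78 °C; cold aqueous work-up, kept as a dried ethereal solution below 0 °C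
Reagents that add atoms: none
Why: β-Elimination of HCl by the first equivalent of n-BuLi gives 8, chlorine–lithium exchange by the second gives 9, and cold protonation releases the heat-sensitive terminal ynol ether (dichlorovinyl ether route to ynol ethers).

Step 6
Reactants: 4 methyl (3R)-3-(2-chloro-2-oxoethyl)hexanoate; 10 tert-butoxyacetylene
Product: 12 methyl (3R)-3-(2-tert-butoxy-4-oxocyclobut-2-en-1-yl)hexanoate, via aldoketene 11 (not isolated)
Conditions: 10 (2.5 equiv), Et3N (1.2 equiv, added over 4 h), Et2O, 0 → 25 °C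
Reagents that add atoms: none
Why: Dehydrochlorination of 4 generates aldoketene 11 at low concentration, which is trapped in a regioselective ketene–ynol ether [2+2] cycloaddition (nucleophilic CH terminus of 10 to the ketene carbonyl carbon) to give the 4-substituted 3-alkoxycyclobutenone; the new ring stereocentre is immaterial because it becomes aromatic, and the side-chain centre, β to both carbonyl groups, cannot enolise.

Step 7
Reactants: 13 pent-4-en-1-yne
Product: 16 triisopropyl(pent-4-en-1-yn-1-yloxy)silane, via lithium pent-4-en-1-ynide 14 (not isolated), via lithium pent-4-en-1-yn-1-olate 15 (not isolated)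
Conditions: n-BuLi, THF, −78 °C; t-BuOOLi (from t-BuOOH and LiN(SiMe3)2), −78 → 0 °C; i-Pr3SiOTf, −78 °C
Reagents that add atoms: tert-butyl hydroperoxide, CC(C)(C)OO; triisopropylsilyl trifluoromethanesulfonate, CC(C)[Si](C(C)C)(C(C)C)OS(=O)(=O)C(F)(F)F
Why: Electrophilic oxygenation of acetylide 14 by lithium tert-butylperoxide gives ynolate 15, which the bulky silyl triflate captures on oxygen (ynolate O-silylation) to give an isolable siloxyalkyne.

Step 8
Reactants: 12 methyl (3R)-3-(2-tert-butoxy-4-oxocyclobut-2-en-1-yl)hexanoate; 16 triisopropyl(pent-4-en-1-yn-1-yloxy)silane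
Product: 21 methyl (3R)-3-[6-tert-butoxy-2-hydroxy-3-(prop-2-enyl)-4-(triisopropylsilyloxy)phenyl]hexanoate, via vinylketene 17 (not isolated), via vinylcyclobutenone adduct 18 (not isolated), via dienylketene 19 (not isolated), via cyclohexadienone 20 (not isolated)
Conditions: 16 (1.5 equiv), toluene, 80 → 110 °C, sealed tube
Reagents that add atoms: none
Why: Thermal conrotatory 4π opening of 12 gives vinylketene 17, whose ketene C=C undergoes [2+2] cycloaddition with 16 (allyl-bearing carbon to the ketene carbonyl carbon, forming C6–C7; oxygen-bearing carbon to the ketene α-carbon, forming C4a–C5) to give 18, and 4π opening of 18 gives dienylketene 19. Ring A then closes in the 6π-disrotatory electrocyclic mode (C7–C8 bond) to dienone 20, which tautomerises to phenol 21. The closest known reaction type is the Danheiser benzannulation of cyclobutenones with siloxyalkynes, together with the thermal conversion of 3-alkoxycyclobutenones and ynol ethers into 3,5-dialkoxyphenols. No stereocentre is created: the ring stereocentre of 12 is destroyed and the non-enolisable side-chain centre is carried through unchanged. The selectivity needed is the orientation of the [2+2] step, and it is secured by the polarisation of the ynol ether (nucleophilic β-carbon, cation-stabilising α-carbon), which places the allyl group between two oxygens and leaves O–C7 as free hydroxyl, O–C5 as silyl ether and O–C8a as tert-butyl ether.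

Step 9
Reactants: 21 methyl (3R)-3-[6-tert-butoxy-2-hydroxy-3-(prop-2-enyl)-4-(triisopropylsilyloxy)phenyl]hexanoate
Product: 22 (3R)-3-[6-tert-butoxy-2-hydroxy-3-(prop-2-enyl)-4-(triisopropylsilyloxy)phenyl]hexanoic acid
Conditions: LiOH (3 equiv), THF/H2O (3:1), 25 °C; 1 M HCl to pH 3, 0 °C
Reagents that add atoms: lithium hydroxide, [Li+].[OH-]
Why: Saponification (BAC2 ester hydrolysis) frees the carboxylic acid, the hindered aryl silyl ether and the tert-butyl ether on the phenoxide-enriched ring being expected to survive, and any lactone formed thermally in step 8 converges on the same acid.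

Step 10
Reactants: 22 (3R)-3-[6-tert-butoxy-2-hydroxy-3-(prop-2-enyl)-4-(triisopropylsilyloxy)phenyl]hexanoic acid
Product: 23 (4R)-5-tert-butoxy-8-(prop-2-enyl)-4-propyl-7-(triisopropylsilyloxy)-3,4-dihydro-2H-chromen-2-one
Conditions: i-PrN=C=N-i-Pr, DMAP (10 mol %), CH2Cl2, 0 → 25 °C
Reagents that add atoms: none
Why: Carbodiimide-mediated lactonisation (Steglich esterification) onto the only free phenol ties the carboxyl group and O–C7 together as a dihydrocoumarin before O–C8a is unmasked, so that later steps meet a single free phenol and no ester that it could attack.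

Step 11
Reactants: 23 (4R)-5-tert-butoxy-8-(prop-2-enyl)-4-propyl-7-(triisopropylsilyloxy)-3,4-dihydro-2H-chromen-2-one
Product: 24 (4R)-5-hydroxy-8-(prop-2-enyl)-4-propyl-7-(triisopropylsilyloxy)-3,4-dihydro-2H-chromen-2-one
Conditions: CF3CO2H/CH2Cl2 (1:4), Et3SiH (3 equiv), 0 °C
Reagents that add atoms: none
Why: Acid-induced SN1 cleavage of the aryl tert-butyl ether, with Et3SiH trapping the tert-butyl cation so that C4a is not alkylated, unmasks the C8a phenol while the aryl silyl ether, the lactone and the monosubstituted alkene (chosen in place of the acid-labile prenyl group) stay inert.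

Step 12
Reactants: 24 (4R)-5-hydroxy-8-(prop-2-enyl)-4-propyl-7-(triisopropylsilyloxy)-3,4-dihydro-2H-chromen-2-one; 25 tigloyl chloride
Product: 26 (4R)-5-hydroxy-6-[(E)-2-methylbut-2-enoyl]-8-(prop-2-enyl)-4-propyl-7-(triisopropylsilyloxy)-3,4-dihydro-2H-chromen-2-one
Conditions: 25 (1.2 equiv), TiCl4 (2.2 equiv), CH2Cl2, −78 → 0 °C; product used promptly
Reagents that add atoms: none
Why: TiCl4-mediated ortho-selective Friedel–Crafts acylation (Fries-type C-acylation of a phenol) takes place at C4a, the only unsubstituted ring carbon, which is activated by the ortho hydroxyl, ortho silyloxy and para acyloxy groups, and the low temperature is meant to keep the silyl ether on and the enone open.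

Step 13
Reactants: 26 (4R)-5-hydroxy-6-[(E)-2-methylbut-2-enoyl]-8-(prop-2-enyl)-4-propyl-7-(triisopropylsilyloxy)-3,4-dihydro-2H-chromen-2-one
Product: 27 (2R,3S,10R)-2,3-dimethyl-6-(prop-2-enyl)-10-propyl-5-(triisopropylsilyloxy)-2,3,9,10-tetrahydro-4H,8H-pyrano[2,3-f]chromene-4,8-dione
Conditions: (−)-quinine (20 mol %), PhCl, 25 °C
Reagents that add atoms: none
Why: Quinine-catalysed asymmetric intramolecular oxa-Michael addition (6-endo-trig) of the C8a phenol to the tigloyl enone, in which the alkaloid-bound phenoxide adds to one face of the β-carbon to set C2 (R) and kinetic protonation of the enol sets C3 (S), should give the cis-2,3-dimethylchromanone, the C5 oxygen being blocked as its silyl ether so that only one ring can close.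

Step 14
Reactants: 27 (2R,3S,10R)-2,3-dimethyl-6-(prop-2-enyl)-10-propyl-5-(triisopropylsilyloxy)-2,3,9,10-tetrahydro-4H,8H-pyrano[2,3-f]chromene-4,8-dione
Product: 28 (2R,3S,10R)-2,3-dimethyl-6-(3-methylbut-2-enyl)-10-propyl-5-(triisopropylsilyloxy)-2,3,9,10-tetrahydro-4H,8H-pyrano[2,3-f]chromene-4,8-dione
Conditions: second-generation Grubbs catalyst RuCl2(=CHPh)(PCy3)(H2IMes) (5 mol %), 2-methyl-2-butene/CH2Cl2 (1:1), 40 °C, sealed tube
Reagents that add atoms: 2-methyl-2-butene, CC=C(C)C
Why: Olefin cross-metathesis of the terminal allyl group with excess 2-methyl-2-butene installs the prenyl group under neutral conditions that leave the epimerisable C3 centre, the lactone and the silyl ether untouched.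

Step 15
Reactants: 28 (2R,3S,10R)-2,3-dimethyl-6-(3-methylbut-2-enyl)-10-propyl-5-(triisopropylsilyloxy)-2,3,9,10-tetrahydro-4H,8H-pyrano[2,3-f]chromene-4,8-dione
Product: 29 (2R,3S,10R)-5-hydroxy-2,3-dimethyl-6-(3-methylbut-2-enyl)-10-propyl-2,3,9,10-tetrahydro-4H,8H-pyrano[2,3-f]chromene-4,8-dione
Conditions: Bu4NF/AcOH (1:1, 1.5 equiv), THF, 0 °C
Reagents that add atoms: none
Why: Fluoride-induced cleavage of the aryl silyl ether, made easy by the ortho carbonyl group, is buffered with acetic acid so that neither epimerisation at C3 nor retro-oxa-Michael opening is promoted by base.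

Step 16
Reactants: 29 (2R,3S,10R)-5-hydroxy-2,3-dimethyl-6-(3-methylbut-2-enyl)-10-propyl-2,3,9,10-tetrahydro-4H,8H-pyrano[2,3-f]chromene-4,8-dione
Product: 30 methyl (3R)-3-[(2R,3S)-5,7-dihydroxy-2,3-dimethyl-6-(3-methylbut-2-enyl)-4-oxo-3,4-dihydro-2H-chromen-8-yl]hexanoate
Conditions: K2CO3 (2 equiv), MeOH, 0 °C; AcOH to pH 7
Reagents that add atoms: methanol, CO
Why: Base-mediated transesterification of the aryl lactone with methanol releases the C7 phenol and the methyl ester in one operation, and deprotonation of the C5 and C7 phenols should turn the ketone into a vinylogous carboxylate that shields the cis C2/C3 centres from enolisation during the short, cold reaction.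

**Compound list**

1 | 3-propylglutaric acid | CCCC(CC(=O)O)CC(=O)O | starting material
2 | 3-propylglutaric anhydride (4-propyloxane-2,6-dione) | CCCC1CC(=O)OC(=O)C1 | intermediate
3 | (3S)-3-(2-methoxy-2-oxoethyl)hexanoic acid | CCC[C@H](CC(=O)OC)CC(=O)O | intermediate
4 | methyl (3R)-3-(2-chloro-2-oxoethyl)hexanoate | CCC[C@H](CC(=O)OC)CC(=O)Cl | intermediate
5 | trichloroethylene | ClC=C(Cl)Cl | starting material
6 | dichloroacetylene (transient) | ClC#CCl | intermediate
7 | tert-butyl (E)-1,2-dichlorovinyl ether | CC(C)(C)O/C(Cl)=C\Cl | intermediate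
8 | 1-tert-butoxy-2-chloroacetylene (transient) | CC(C)(C)OC#CCl | intermediate
9 | lithium tert-butoxyacetylide (transient) | [Li]C#COC(C)(C)C | intermediate
10 | tert-butoxyacetylene | C#COC(C)(C)C | intermediate
11 | methyl (3R)-3-(2-oxoethenyl)hexanoate (aldoketene, transient) | CCC[C@H](CC(=O)OC)C=C=O | intermediate
12 | methyl (3R)-3-(2-tert-butoxy-4-oxocyclobut-2-en-1-yl)hexanoate (both epimers at the ring carbon) | CCC[C@H](CC(=O)OC)C1C(=O)C=C1OC(C)(C)C | intermediate
13 | pent-4-en-1-yne | C=CCC#C | starting material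
14 | lithium pent-4-en-1-ynide (transient) | [Li]C#CCC=C | intermediate
15 | lithium pent-4-en-1-yn-1-olate (transient) | [Li]OC#CCC=C | intermediate
16 | triisopropyl(pent-4-en-1-yn-1-yloxy)silane | C=CCC#CO[Si](C(C)C)(C(C)C)C(C)C | intermediate
17 | methyl (3R)-3-(2-tert-butoxy-4-oxobuta-1,3-dien-1-yl)hexanoate (vinylketene, transient) | CCC[C@H](CC(=O)OC)C=C(OC(C)(C)C)C=C=O | intermediate
18 | methyl (3R)-3-{2-tert-butoxy-2-[4-oxo-3-(prop-2-enyl)-2-(triisopropylsilyloxy)cyclobut-2-en-1-yl]ethenyl}hexanoate (transient) | CCC[C@H](CC(=O)OC)C=C(OC(C)(C)C)C1C(=O)C(CC=C)=C1O[Si](C(C)C)(C(C)C)C(C)C | intermediate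
19 | methyl (3R)-3-[2-tert-butoxy-6-oxo-5-(prop-2-enyl)-4-(triisopropylsilyloxy)hexa-1,3,5-trien-1-yl]hexanoate (dienylketene, transient) | CCC[C@H](CC(=O)OC)C=C(OC(C)(C)C)C=C(O[Si](C(C)C)(C(C)C)C(C)C)C(CC=C)=C=O | intermediate
20 | methyl (3R)-3-[6-tert-butoxy-2-oxo-3-(prop-2-enyl)-4-(triisopropylsilyloxy)cyclohexa-3,5-dien-1-yl]hexanoate (transient) | CCC[C@H](CC(=O)OC)C1C(=O)C(CC=C)=C(O[Si](C(C)C)(C(C)C)C(C)C)C=C1OC(C)(C)C | intermediate
21 | methyl (3R)-3-[6-tert-butoxy-2-hydroxy-3-(prop-2-enyl)-4-(triisopropylsilyloxy)phenyl]hexanoate | CCC[C@H](CC(=O)OC)c1c(O)c(CC=C)c(O[Si](C(C)C)(C(C)C)C(C)C)cc1OC(C)(C)C | intermediate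
22 | (3R)-3-[6-tert-butoxy-2-hydroxy-3-(prop-2-enyl)-4-(triisopropylsilyloxy)phenyl]hexanoic acid | CCC[C@H](CC(=O)O)c1c(O)c(CC=C)c(O[Si](C(C)C)(C(C)C)C(C)C)cc1OC(C)(C)C | intermediate
23 | (4R)-5-tert-butoxy-8-(prop-2-enyl)-4-propyl-7-(triisopropylsilyloxy)-3,4-dihydro-2H-chromen-2-one | CCC[C@@H]1CC(=O)Oc2c(CC=C)c(O[Si](C(C)C)(C(C)C)C(C)C)cc(OC(C)(C)C)c21 | intermediate
24 | (4R)-5-hydroxy-8-(prop-2-enyl)-4-propyl-7-(triisopropylsilyloxy)-3,4-dihydro-2H-chromen-2-one | CCC[C@@H]1CC(=O)Oc2c(CC=C)c(O[Si](C(C)C)(C(C)C)C(C)C)cc(O)c21 | intermediate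
25 | tigloyl chloride [(E)-2-methylbut-2-enoyl chloride] | C/C=C(\C)C(=O)Cl | starting material
26 | (4R)-5-hydroxy-6-[(E)-2-methylbut-2-enoyl]-8-(prop-2-enyl)-4-propyl-7-(triisopropylsilyloxy)-3,4-dihydro-2H-chromen-2-one | CCC[C@@H]1CC(=O)Oc2c(CC=C)c(O[Si](C(C)C)(C(C)C)C(C)C)c(C(=O)/C(C)=C/C)c(O)c21 | intermediate
27 | (2R,3S,10R)-2,3-dimethyl-6-(prop-2-enyl)-10-propyl-5-(triisopropylsilyloxy)-2,3,9,10-tetrahydro-4H,8H-pyrano[2,3-f]chromene-4,8-dione | CCC[C@@H]1CC(=O)Oc2c(CC=C)c(O[Si](C(C)C)(C(C)C)C(C)C)c3c(c21)O[C@H](C)[C@H](C)C3=O | intermediate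
28 | (2R,3S,10R)-2,3-dimethyl-6-(3-methylbut-2-enyl)-10-propyl-5-(triisopropylsilyloxy)-2,3,9,10-tetrahydro-4H,8H-pyrano[2,3-f]chromene-4,8-dione | CCC[C@@H]1CC(=O)Oc2c(CC=C(C)C)c(O[Si](C(C)C)(C(C)C)C(C)C)c3c(c21)O[C@H](C)[C@H](C)C3=O | intermediate
29 | (2R,3S,10R)-5-hydroxy-2,3-dimethyl-6-(3-methylbut-2-enyl)-10-propyl-2,3,9,10-tetrahydro-4H,8H-pyrano[2,3-f]chromene-4,8-dione | CCC[C@@H]1CC(=O)Oc2c(CC=C(C)C)c(O)c3c(c21)O[C@H](C)[C@H](C)C3=O | intermediate
30 | methyl (3R)-3-[(2R,3S)-5,7-dihydroxy-2,3-dimethyl-6-(3-methylbut-2-enyl)-4-oxo-3,4-dihydro-2H-chromen-8-yl]hexanoate | CCC[C@H](CC(=O)OC)c1c(O)c(CC=C(C)C)c(O)c2c1O[C@H](C)[C@H](C)C2=O | target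

**Step count and risks**

Total steps: 16. Longest linear sequence: 13 steps (steps 1–3, 6, 8–16, from 1 to 30).

Steps most likely to fail:

1. Step 8. Capture of vinylketene 17 by the internally substituted siloxyalkyne 16 may be too slow. The ketene could then dimerise or acylate the product phenol, or the tert-butyl enol ether could lose isobutene at the temperature needed for ring opening. Fallback (sets out from 12, returns at 21): the annulation is run with the unhindered terminal partner (triisopropylsilyloxy)ethyne F1, which should give methyl (3R)-3-[2-tert-butoxy-6-hydroxy-4-(triisopropylsilyloxy)phenyl]hexanoate F2 with C6 still unsubstituted. O-Allylation of the free phenol (allyl bromide, K2CO3, acetone) gives methyl (3R)-3-[2-tert-butoxy-6-(prop-2-enyloxy)-4-(triisopropylsilyloxy)phenyl]hexanoate F3. An aromatic Claisen rearrangement (PhNEt2, 180 °C) then moves the allyl group to C6, the only free ortho position because C8 is blocked, and rejoins the route at 21.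

2. Step 12. The Lewis acid may strip the silyl ether next to the new ketone and promote uncatalysed closure of the enone onto either flanking oxygen, which would erode regio- and enantiocontrol before step 13; O-acylation without migration to carbon is the other failure. Fallback (sets out from 24, returns at 26): iodination at C4a with N-iodosuccinimide (MeCN, 0 °C) should give (4R)-5-hydroxy-6-iodo-8-(prop-2-enyl)-4-propyl-7-(triisopropylsilyloxy)-3,4-dihydro-2H-chromen-2-one F4. A carbonylative Stille coupling with tributyl[(E)-but-2-en-2-yl]stannane (Pd(PPh3)4, CO 1 atm, dioxane, 80 °C) then installs the tigloyl group with retention of alkene geometry and without any Lewis acid, giving 26.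

3. Step 13. Facial selectivity may be poor or turnover slow with the twisted, ortho-silyloxy aryl ketone, and a racemic background cyclisation or drift to the trans isomer may compete. Fallback (sets out from 24, returns at 27, replacing steps 12 and 13): both ring stereocentres are taken from the chiral pool. Fráter–Seebach methylation of tert-butyl (S)-3-hydroxybutanoate gives tert-butyl (2S,3S)-3-hydroxy-2-methylbutanoate F5. Mitsunobu etherification of phenol 24 with F5 (PPh3, DIAD, toluene, 0 → 25 °C) inverts the carbinol centre and should give tert-butyl (2S,3R)-2-methyl-3-{[(4R)-2-oxo-8-(prop-2-enyl)-4-propyl-7-(triisopropylsilyloxy)-3,4-dihydro-2H-chromen-5-yl]oxy}butanoate F6. CF3CO2H in CH2Cl2 at 0 °C cleaves the tert-butyl ester to (2S,3R)-2-methyl-3-{[(4R)-2-oxo-8-(prop-2-enyl)-4-propyl-7-(triisopropylsilyloxy)-3,4-dihydro-2H-chromen-5-yl]oxy}butanoic acid F7. Intramolecular Friedel–Crafts acylation at C4a through the mixed anhydride ((CF3CO)2O, CH2Cl2, 0 °C) then closes the chromanone to 27, with C2 fixed by the inversion and C3 by the alkylation.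

Further compounds

F1 | step 8 | (triisopropylsilyloxy)ethyne | C#CO[Si](C(C)C)(C(C)C)C(C)C
F2 | step 8 | methyl (3R)-3-[2-tert-butoxy-6-hydroxy-4-(triisopropylsilyloxy)phenyl]hexanoate | CCC[C@H](CC(=O)OC)c1c(O)cc(O[Si](C(C)C)(C(C)C)C(C)C)cc1OC(C)(C)C
F3 | step 8 | methyl (3R)-3-[2-tert-butoxy-6-(prop-2-enyloxy)-4-(triisopropylsilyloxy)phenyl]hexanoate | CCC[C@H](CC(=O)OC)c1c(OCC=C)cc(O[Si](C(C)C)(C(C)C)C(C)C)cc1OC(C)(C)C
F4 | step 12 | (4R)-5-hydroxy-6-iodo-8-(prop-2-enyl)-4-propyl-7-(triisopropylsilyloxy)-3,4-dihydro-2H-chromen-2-one | CCC[C@@H]1CC(=O)Oc2c(CC=C)c(O[Si](C(C)C)(C(C)C)C(C)C)c(I)c(O)c21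
F5 | step 13 | tert-butyl (2S,3S)-3-hydroxy-2-methylbutanoate | C[C@H](O)[C@H](C)C(=O)OC(C)(C)C
F6 | step 13 | tert-butyl (2S,3R)-2-methyl-3-{[(4R)-2-oxo-8-(prop-2-enyl)-4-propyl-7-(triisopropylsilyloxy)-3,4-dihydro-2H-chromen-5-yl]oxy}butanoate | CCC[C@@H]1CC(=O)Oc2c(CC=C)c(O[Si](C(C)C)(C(C)C)C(C)C)cc(O[C@H](C)[C@H](C)C(=O)OC(C)(C)C)c21
F7 | step 13 | (2S,3R)-2-methyl-3-{[(4R)-2-oxo-8-(prop-2-enyl)-4-propyl-7-(triisopropylsilyloxy)-3,4-dihydro-2H-chromen-5-yl]oxy}butanoic acid | CCC[C@@H]1CC(=O)Oc2c(CC=C)c(O[Si](C(C)C)(C(C)C)C(C)C)cc(O[C@H](C)[C@H](C)C(=O)O)c21
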